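## Structural features

The target is a C24 norsesterterpenoid peroxy acid built from three parts. The first is a cis-fused 1,1,3,6-tetramethylhexahydronaphthalene: ring A is C4a, C5, C6, C7, C8, C8a with the C5=C6 alkene, and ring B is C1, C2, C3, C4, C4a, C8a with the tetrasubstituted C2=C3 alkene. The second is a CH2CH2 link from C2, and the third is a 1,2-dioxane whose quaternary C6' carries the link and a methyl group and whose C3' carries a 2-propanoic acid (Cα). The five stereocentres form two groups that cannot influence each other. C4a and C8a are neighbours at the ring fusion (4aR,8aS, both hydrogens on one face). C3' and Cα are neighbours (both R, C3'–O anti to the Cα methyl in the zigzag), and C6' (R) is 1,4-related to C3' across the O–O bond. The fragile groups are the O–O bond (reductants, phosphines, low-valent metals, base acting on C3'–H or on a carbonyl-activated Cα–H), the acid-sensitive tetrasubstituted alkene and the epimerisable Cα. The real difficulty is threefold: the quaternary C1 wedged between the C8a stereocentre and the tetrasubstituted alkene; a cis ring fusion in a carbocycle with no heteroatom to steer it; and a fully substituted peroxy carbon of defined configuration. Ring A carries functionality only at C5/C6, so any activating group used to build the carbocycle must later leave without moving that alkene. The key step exploits the fact that C1 (two methyl groups) is bonded to C8a, and that C8a is β to C7 in ring A. A tertiary radical at C1, generated from an isopropenyl group on a chain anchored at C4a, can therefore add to a C7-carbonyl-activated C8=C8a bond, so that C4a dictates C8a.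

## Logic of the disconnections

**40 ⇒ 38 ⇒ 37.** No skeletal bond is cut; the carboxyl carbon is taken back to a silyl-protected CH2OH. The reason is that a carbonyl at this carbon would make Cα–H acidic while C3' carries a leaving group or a peroxide (elimination). The gain is that the peroxide ring can be built and coupled without that liability. The demand is a final oxidation that spares O–O, both alkenes and Cα.

**37 ⇒ 18 + 35 (through 36).** The C2–CH2 bond (sp2–sp3) is cut. It lies between the two stereochemical domains, so each fragment (14 and 10 carbons) can be made enantioselectively on its own, and any minor enantiomer surfaces later as a separable diastereomer. The demand is a hydroboration and a palladium-catalysed coupling that tolerate the peroxide and a hindered electrophile.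

**18 ⇒ 17 ⇒ 16 ⇒ 15.** The C2–O bond of 18 is traced to a ketone whose only enolisable position is C3 (C1 is quaternary), so the C2=C3 alkene position is unambiguous. The gain is that C2 and C3 need no stereocontrol anywhere earlier. The demand is removal of a very hindered silyl group.

**15 ⇒ 14 ⇒ 13 ⇒ 12 ⇒ 11.** The C5=C6 alkene is placed in conjugation with a C7 carbonyl, which is then traced to a saturated ketone. A C7 carbonyl is exactly what activates C8a for the key step. The demand is dehydrogenation towards C6 only, and carbonyl removal without alkene migration.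

**11 ⇒ 10.** The C1–C8a bond is cut. It is the only bond joining the quaternary carbon to a stereocentre, and cutting it removes ring B, the quaternary centre and one stereocentre at once, leaving a monocyclic enone with a single controlled centre. The demand is cis-selective closure and hydrogen-atom transfer to the right alkene.

**10 ⇒ 9 ⇒ 8 ⇒ 6 + 7.** The C6–CH3 bond is cut (enolate alkylation), then the C8=C8a bond (aldol condensation) and the C4a–C5 bond (conjugate addition). Ring A falls apart into an acyclic aldehyde and a four-carbon enone, and the single stereocentre becomes the α-carbon of an aldehyde, where amine catalysis can set it. The demand is high enantiofacial control and no epimerisation before ring closure.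

**6 ⇒ 4 ⇒ 3 ⇒ 1 + 2.** The aldehyde is unmasked from a trisubstituted alkene and the C1–C2 bond is cut to an alkenyl organometallic and an aldehyde. This gives two commercial building blocks. The demand is cleavage of one alkene in the presence of the isopropenyl group.

**35 ⇒ 34 ⇒ 33.** The vinyl carbon is removed (one-carbon olefination) and the aldehyde is traced to a primary alcohol. The demand is olefination of a non-enolisable α-peroxy aldehyde without O–O reduction.

**33 ⇒ 32 ⇒ 31.** O–C3' is cut first, then O–C6'. Both C–O bonds of the peroxide arise by displacement with inversion, so both stereocentres are traced to C–O stereocentres of opposite configuration, one a sulfonate and one an epoxide. The gain is that the O–O unit comes from the simplest two-oxygen nucleophile. The demand is inversion at a tertiary carbon and selective reaction of the peroxide anion.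

**31 ⇒ 30 ⇒ 29 ⇒ 28 ⇒ 26 + 27.** The Cα–C3' bond is cut (auxiliary-controlled syn aldol). Two adjacent centres come from one reliable step. The demand is that the epoxide survive a boron Lewis acid and a free neighbouring hydroxyl until step 21.

**26 ⇒ 24 ⇒ 21 + 22, and 21 ⇒ 19.** The C4'–C5' bond is cut (organocopper opening) and the epoxide is traced to an allylic alcohol. The quaternary C–O centre comes from a catalytic asymmetric epoxidation. The demand is attack at the epoxide CH2 and not at the sulfonate, since the other regiochemistry would give the enantiomer.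

## Other disconnections considered

**Alternative 1:** The cut removes C4a–C8a and C1–C2 together and unfolds both rings to a linear C15 chain, 5-hydroxyfarnesyl acetate A1.
- Forward step: a confined chiral imidodiphosphorimidate acid would ionise the allylic alcohol of A1 to the C4a–C5–C6 allyl cation. The terminal trisubstituted alkene would close ring A at C4a (terpinyl-type closure). The C1 cation would then be taken up by the C2=C3 alkene with loss of the C2 proton, giving the acetate A2.
- In its favour: one step makes both rings, the quaternary C1, both ring-fusion centres and both alkenes in their final positions. A2 already carries the C2 carbon arm, no carbonyl has to be removed, and the carbocycle needs no protecting group.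
- Where it is better: step count and atom economy. A2 would lie perhaps four to six operations from a farnesyl feedstock, against fourteen steps to 18 here.
- Against it here: enantiofacial control over a free allyl cation formed by alcohol ionisation, with the cis fusion fixed in the same bond formation, has no secure counterpart for this substrate class. The cations can lose a proton at three stages, need the cisoid allyl geometry, and can be intercepted by the acetate carbonyl. A2 would still need conversion to a phosphonium salt, an olefination and a diimide reduction to reach the chain.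
- Comparison: structurally both plans give the same bicyclic core. Mechanistically, the chosen radical closure takes its stereocontrol from an existing centre (C4a) and a polarity-matched, well-mapped reaction type, while the cationic cascade would have to establish a new selectivity. The alternative is the better in brevity; the chosen plan is the better in predictability.

**Alternative 2:** The cut is O–C6' of the dioxane.
- Forward step: the secondary hydroperoxide A3, tethered to a 2,2-disubstituted epoxide, would be treated with camphorsulfonic acid. The terminal peroxide oxygen opens the epoxide at its tertiary carbon (6-exo) with inversion and gives the dioxanyl methanol A4. A4 is the same compound as 33, and A3 the same as F7.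
- Where it is better: the quaternary C6' is formed intramolecularly under acid, so its stereochemical fidelity should be higher than in the intermolecular perhydrolysis of step 22. It also never exposes a β-hydroxy peroxide to base.
- Against it: A3 has to come from an intermolecular SN2 displacement at the β-branched secondary C3' by a hydroperoxide nucleophile, the least efficient kind of peroxide alkylation (elimination, low conversion). A free hydroperoxide must also be handled next to an acid-labile epoxide.
- Comparison: the outcome is structurally identical and starts from the same mesylate 31; only the order of the two C–O bond formations is reversed, and the step count is equal. The chosen order makes the difficult displacement at the secondary carbon intramolecular and accepts a less certain inversion at the tertiary carbon; the alternative does the opposite. It is not a rival of the key step, because it addresses the heterocycle only. It is therefore held as the fallback for step 22.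

**Alternative 3:** The cut removes C4a–C8a and C7–C8 and builds ring A from the diene A5 and prop-2-enal A6.
- Forward step: 5-benzyl-2,2,3-trimethylimidazolidin-4-one hydrochloride (the enantiomer that shields the appropriate face) converts A6 into an iminium ion. Endo [4+2] addition to the E-diene A5 gives the aldehyde A7, with the future C4 and C1 carbons cis and the C5=C6 alkene and its methyl group in place.
- In its favour: it is a known catalytic reaction type that sets both ring-fusion centres in one step. It is the equal of the chosen plan in absolute control. It is the better in that the cis relationship follows from a concerted endo transition state, and in that ring A arrives with its alkene, so steps 8 to 11 of the chosen route would disappear.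
- Against it here: ring B is still missing, and with it the hard part. The formyl carbon must become the quaternary C1 (two methyl groups and the bond to C2) next to C8a, whose hydrogen is α to the aldehyde and can epimerise to the trans series in the catalytic step and in every later enolisation. The tetrasubstituted C2=C3 alkene must then be closed, and A5 is volatile and prone to polymerise.
- Comparison: the chosen key step forms exactly the C1–C8a bond that this alternative inherits as a C–CHO bond and must then load with three more carbon substituents. Overall step count is not expected to be lower: ring A in one step against seven, but ring B in perhaps eight to ten against one.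

Key step: step 7

Remarks on the chemistry (assumptions):
- Locants C1–C8a (carbocycle) and C3', C6', Cα (dioxane part) follow the target numbering in all names, also where systematic rules would number differently. TBS = tert-butyldimethylsilyl; TBDPS = tert-butyldiphenylsilyl.
- The tether carbons C2 and C3 and the ring carbon C6 are carried as stereoisomer mixtures from 3 to 17. They are erased in steps 8, 13 and 14, and all isomers converge on 18.
- The configuration of 10 and the ring fusion of 11 were re-derived from the target and found consistent; no correction was needed. The ring stereocentre is (4S) in 9 and (4R) in 10 only because the new methyl group changes the CIP ranking.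
- The enantiomeric purity from steps 4 and 15 is assumed high. Residual minor enantiomers would become diastereomers at step 26 and are removed there.

## Route

Step 1
Reactants: 1 2,6-dimethylhept-5-enal; 2 prop-1-en-2-ylmagnesium bromide
Product: 3 2,4,8-trimethylnona-1,7-dien-3-ol
Conditions: THF, −78 → 0 °C; aqueous work-up
Reagents that add atoms: none
Why: 1,2-Addition of an alkenyl Grignard reagent to an aldehyde; the new carbinol centre (future C2) and the α-methyl centre (future C3) are spectators erased in steps 13 and 14, so no control is needed.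

Step 2
Reactants: 3 2,4,8-trimethylnona-1,7-dien-3-ol
Product: 4 tert-butyldimethyl[(2,4,8-trimethylnona-1,7-dien-3-yl)oxy]silane
Conditions: TBSOTf, 2,6-lutidine, CH2Cl2, 0 °C
Reagents that add atoms: tert-butyldimethylsilyl trifluoromethanesulfonate, CC(C)(C)[Si](C)(C)OS(=O)(=O)C(F)(F)F
Why: Silyl ether formation with a silyl triflate caps the hindered allylic alcohol, which would otherwise close onto the aldehyde of step 3 as a lactol; the ether should survive the enolate, radical and Lewis-acid steps up to step 12.

Step 3
Reactants: 4 tert-butyldimethyl[(2,4,8-trimethylnona-1,7-dien-3-yl)oxy]silane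
Product: 6 5-[(tert-butyldimethylsilyl)oxy]-4,6-dimethylhept-6-enal, via secondary ozonide 5 (not isolated)
Conditions: O3 (about 1 equiv, Sudan Red 7B end point), CH2Cl2, −78 °C; then Me2S, −78 °C → rt
Reagents that add atoms: ozone, [O-][O+]=O
Why: Chemoselective ozonolysis with reductive work-up; the electron-rich trisubstituted alkene reacts much faster with electrophilic ozone than the 1,1-disubstituted alkene, which is deactivated and shielded by the allylic silyloxy group.

Step 4
Reactants: 6 5-[(tert-butyldimethylsilyl)oxy]-4,6-dimethylhept-6-enal; 7 but-3-en-2-one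
Product: 8 (2S)-5-[(tert-butyldimethylsilyl)oxy]-4,6-dimethyl-2-(3-oxobutyl)hept-6-enal
Conditions: (S)-2-(methoxydiphenylmethyl)pyrrolidine (10 mol %), ethyl 3,4-dihydroxybenzoate (20 mol %), neat, 4 °C
Reagents that add atoms: none
Why: Enamine-catalysed asymmetric Michael addition of an aldehyde to a vinyl ketone; the (S)-diarylprolinol ether forms the E-enamine and blocks one face, so the enone adds to the open face and sets the future C4a centre as (2S) whatever the remote racemic centres are.

Step 5
Reactants: 8 (2S)-5-[(tert-butyldimethylsilyl)oxy]-4,6-dimethyl-2-(3-oxobutyl)hept-6-enal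
Product: 9 (4S)-4-{3-[(tert-butyldimethylsilyl)oxy]-2,4-dimethylpent-4-en-1-yl}cyclohex-2-en-1-one
Conditions: KOH (0.1 M aq, cat.), n-Bu4NOH (cat.), Et2O/THF, rt → 40 °C
Reagents that add atoms: none
Why: Intramolecular aldol condensation of the 1,5-ketoaldehyde (Robinson-type ring closure) gives the 4-substituted cyclohexenone; the stereocentre ends up γ to the carbonyl, where dilute hydroxide should not epimerise it.

Step 6
Reactants: 9 (4S)-4-{3-[(tert-butyldimethylsilyl)oxy]-2,4-dimethylpent-4-en-1-yl}cyclohex-2-en-1-one
Product: 10 (4R)-4-{3-[(tert-butyldimethylsilyl)oxy]-2,4-dimethylpent-4-en-1-yl}-6-methylcyclohex-2-en-1-one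
Conditions: LiN(i-Pr)2, THF, −78 °C; MeI, −78 → −20 °C
Reagents that add atoms: iodomethane, CI
Why: Kinetic α'-deprotonation of the enone and enolate alkylation place the future C6 methyl group; γ-deprotonation, which would touch C4, does not compete under kinetic control, and the new methyl centre is a spectator erased in step 8.

Step 7
Reactants: 10 (4R)-4-{3-[(tert-butyldimethylsilyl)oxy]-2,4-dimethylpent-4-en-1-yl}-6-methylcyclohex-2-en-1-one
Product: 11 (4aR,8aS)-2-[(tert-butyldimethylsilyl)oxy]-1,1,3,6-tetramethyl-cis-decalin-7-one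
Conditions: Fe(acac)3 (30–50 mol %), PhSiH3 (2.5 equiv, slow addition), EtOH/ethylene glycol 5:1, 0.02 M, 60 °C
Reagents that add atoms: none
Why: Fe(acac)3 and PhSiH3 in EtOH form an iron hydride that transfers a hydrogen atom to the terminal CH2 of the electron-rich 1,1-disubstituted alkene, making it the second C1 methyl and leaving a tertiary radical at C1. This nucleophilic radical adds to the electron-poor β-carbon C8a of the enone; the α-keto radical is reduced by divalent iron to the enolate, EtOH protonates it, and trivalent iron is regenerated. The closest known reaction type is the iron-hydride hydrogen-atom-transfer reductive coupling of unactivated alkenes with enones (a Giese-type addition), here intramolecular. Ring B closes in the 6-exo-trig mode (C1, C2, C3, C4, C4a, C8a; C8 stays outside the new ring). The one new stereocentre, C8a, is controlled by C4a: the tether sits pseudo-equatorial on the enone half-chair and the radical must attack C8a axially, which is possible only from the face that gives the cis fusion (4aR,8aS), whereas equatorial attack towards the trans isomer would pass through a twist-boat enolate. The step needs hydrogen-atom transfer to the isopropenyl group and not to the enone, which the hydridic, polarity-matched metal hydride secures, and it needs cyclisation to outrun reduction of the tertiary radical and a 1,5-hydrogen shift from C4a–H, which dilution and slow silane addition favour. The neutral medium avoids γ-deprotonation of the enone, so C4a keeps its configuration.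

Step 8
Reactants: 11 (4aR,8aS)-2-[(tert-butyldimethylsilyl)oxy]-1,1,3,6-tetramethyl-cis-decalin-7-one
Product: 12 (4aR,8aS)-2-[(tert-butyldimethylsilyl)oxy]-1,1,3,6-tetramethyl-7-[(trimethylsilyl)oxy]-1,2,3,4,4a,5,8,8a-octahydronaphthalene
Conditions: Me3SiCl, NaI, Et3N, MeCN, rt → 40 °C
Reagents that add atoms: chlorotrimethylsilane, C[Si](C)(C)Cl
Why: Thermodynamic silyl enol ether formation (Me3SiI made in situ) favours the more substituted C6=C7 enol ether over the C7=C8 isomer next to the congested C8a; this fixes the regiochemistry of the dehydrogenation and removes the C6 spectator centre.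

Step 9
Reactants: 12 (4aR,8aS)-2-[(tert-butyldimethylsilyl)oxy]-1,1,3,6-tetramethyl-7-[(trimethylsilyl)oxy]-1,2,3,4,4a,5,8,8a-octahydronaphthalene
Product: 13 (4aR,8aS)-2-[(tert-butyldimethylsilyl)oxy]-1,1,3,6-tetramethyl-1,2,3,4,4a,8a-hexahydronaphthalen-7(8H)-one
Conditions: Pd(OAc)2 (1.1 equiv), MeCN, rt
Reagents that add atoms: none
Why: Saegusa–Ito oxidation; the palladium enolate undergoes β-hydride elimination towards the ring CH2 (C5) and gives the C5=C6 enone under neutral conditions that leave the now γ-positioned C4a–H untouched.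

Step 10
Reactants: 13 (4aR,8aS)-2-[(tert-butyldimethylsilyl)oxy]-1,1,3,6-tetramethyl-1,2,3,4,4a,8a-hexahydronaphthalen-7(8H)-one
Product: 14 7,7-ethylenedithio ketal (1,3-dithiolane) of 13
Conditions: HSCH2CH2SH, BF3·OEt2 (0.3 equiv), CH2Cl2, −20 → 0 °C
Reagents that add atoms: ethane-1,2-dithiol, SCCS
Why: Lewis-acid-catalysed dithioketalisation; with 1,2-dithiols the double bond of a cyclohexenone stays in place (unlike O-ketalisation), and the α-methyl group disfavours conjugate addition of the thiol.

Step 11
Reactants: 14 7,7-ethylenedithio ketal (1,3-dithiolane) of 13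
Product: 15 tert-butyldimethyl{[(4aR,8aS)-1,1,3,6-tetramethyl-1,2,3,4,4a,7,8,8a-octahydronaphthalen-2-yl]oxy}silane
Conditions: Raney Ni (W-2, acetone-deactivated), EtOH, rt → 50 °C
Reagents that add atoms: none
Why: Mozingo reduction (Raney Ni hydrogenolysis of both C–S bonds) replaces the masked carbonyl by CH2 while the trisubstituted alkene stays, as in the classical conversion of steroidal enones into the corresponding alkenes; a deactivated catalyst and short contact limit alkene migration or saturation.

Step 12
Reactants: 15 tert-butyldimethyl{[(4aR,8aS)-1,1,3,6-tetramethyl-1,2,3,4,4a,7,8,8a-octahydronaphthalen-2-yl]oxy}silane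
Product: 16 (4aR,8aS)-1,1,3,6-tetramethyl-1,2,3,4,4a,7,8,8a-octahydronaphthalen-2-ol
Conditions: HF·pyridine, THF, 0 °C → rt
Reagents that add atoms: none
Why: Fluoride-driven desilylation (Si–F bond formation); HF·pyridine is chosen because the ether sits between a quaternary and a tertiary carbon, and the isolated trisubstituted alkene tolerates the buffered acid.

Step 13
Reactants: 16 (4aR,8aS)-1,1,3,6-tetramethyl-1,2,3,4,4a,7,8,8a-octahydronaphthalen-2-ol
Product: 17 (4aR,8aS)-1,1,3,6-tetramethyl-3,4,4a,7,8,8a-hexahydronaphthalen-2(1H)-one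
Conditions: Dess–Martin periodinane, NaHCO3, CH2Cl2, rt
Reagents that add atoms: none
Why: Dess–Martin oxidation of the hindered secondary alcohol under buffered conditions; it erases the C2 spectator centre, and the C3 centre next to the carbonyl disappears in step 14.

Step 14
Reactants: 17 (4aR,8aS)-1,1,3,6-tetramethyl-3,4,4a,7,8,8a-hexahydronaphthalen-2(1H)-one
Product: 18 (4aR,8aS)-1,1,3,6-tetramethyl-1,4,4a,7,8,8a-hexahydronaphthalen-2-yl trifluoromethanesulfonate
Conditions: KN(SiMe3)2, THF, −78 °C; PhNTf2, −78 → 0 °C
Reagents that add atoms: N-phenylbis(trifluoromethanesulfonimide), O=S(=O)(N(c1ccccc1)S(=O)(=O)C(F)(F)F)C(F)(F)F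
Why: Enol triflate formation by O-sulfonylation of the enolate; C1 is quaternary, so deprotonation can occur only at C3, the tetrasubstituted C2=C3 bond forms regiospecifically, and all C3 epimers converge on one compound.

Step 15
Reactants: 19 2-methylprop-2-en-1-ol
Product: 21 [(2R)-2-methyloxiran-2-yl]methyl 4-methylbenzenesulfonate, via (S)-2-methylglycidol 20 (not isolated)
Conditions: Ti(Oi-Pr)4 (5 mol %), L-(+)-diisopropyl tartrate (6 mol %), t-BuOOH, 4 Å MS, CH2Cl2, −20 °C; then TsCl, Et3N, DMAP (cat.), −10 °C
Reagents that add atoms: tert-butyl hydroperoxide, CC(C)(C)OO; 4-methylbenzenesulfonyl chloride, Cc1ccc(cc1)S(Cl)(=O)=O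
Why: Sharpless asymmetric epoxidation with the L-(+)-tartrate gives (S)-2-methylglycidol, whose quaternary centre becomes C6'; in situ tosylation avoids isolating the volatile, water-soluble epoxy alcohol (the descriptor changes to R only through the CIP ranking).

Step 16
Reactants: 21 [(2R)-2-methyloxiran-2-yl]methyl 4-methylbenzenesulfonate; 22 prop-2-en-1-ylmagnesium bromide
Product: 24 (2R)-2-(but-3-en-1-yl)-2-methyloxirane, via hydroxy tosylate 23 (not isolated)
Conditions: CuI (10 mol %), THF, −40 → −20 °C; then MeOH, K2CO3, rt
Reagents that add atoms: none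
Why: Copper-catalysed Grignard opening of the strained epoxide at its CH2 terminus (far faster than displacement of the neopentyl-type tosylate), then 3-exo-tet closure of the tertiary alkoxide onto the tosylate (Williamson-type epoxide formation); no bond to the stereocentre is broken, so its configuration is kept while the epoxide moves to the other arm.

Step 17
Reactants: 24 (2R)-2-(but-3-en-1-yl)-2-methyloxirane
Product: 26 3-[(2R)-2-methyloxiran-2-yl]propanal, via secondary ozonide 25 (not isolated)
Conditions: O3, CH2Cl2, −78 °C; then Me2S, −78 °C → rt (used as a solution)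
Reagents that add atoms: ozone, [O-][O+]=O
Why: Ozonolysis with reductive work-up turns the vinyl group into the aldehyde; the epoxide is inert to ozone.

Step 18
Reactants: 27 (4R)-4-benzyl-3-propanoyl-1,3-oxazolidin-2-one; 26 3-[(2R)-2-methyloxiran-2-yl]propanal
Product: 28 (4R)-4-benzyl-3-{(2R,3S)-3-hydroxy-2-methyl-5-[(2R)-2-methyloxiran-2-yl]pentanoyl}-1,3-oxazolidin-2-one
Conditions: n-Bu2BOTf, i-Pr2NEt, CH2Cl2, −78 → 0 °C; 26, −78 → 0 °C; then pH 7 buffer, MeOH, H2O2, 0 °C
Reagents that add atoms: none
Why: Evans syn-aldol reaction; the Z-boron enolate of the (R)-benzyl oxazolidinone reacts through a closed chair transition state to the (2R,3S) syn adduct, which sets Cα in its final configuration and C3' in the configuration opposite to the final one, as the later inversion requires.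

Step 19
Reactants: 28 (4R)-4-benzyl-3-{(2R,3S)-3-hydroxy-2-methyl-5-[(2R)-2-methyloxiran-2-yl]pentanoyl}-1,3-oxazolidin-2-one
Product: 29 (2S,3S)-2-methyl-5-[(2R)-2-methyloxiran-2-yl]pentane-1,3-diol
Conditions: LiBH4, MeOH (1 equiv), Et2O, 0 °C
Reagents that add atoms: none
Why: Reductive removal of the auxiliary (imide reduction) gives the 1,3-diol; the carboxyl carbon is kept at the alcohol level so that the C3' sulfonate of step 21 has no acidifying carbonyl next to it, and the non-acidic medium keeps the hydroxyl from opening the epoxide.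

Step 20
Reactants: 29 (2S,3S)-2-methyl-5-[(2R)-2-methyloxiran-2-yl]pentane-1,3-diol
Product: 30 (2S,3S)-1-[(tert-butyldiphenylsilyl)oxy]-2-methyl-5-[(2R)-2-methyloxiran-2-yl]pentan-3-ol
Conditions: TBDPSCl, imidazole, CH2Cl2, 0 °C
Reagents that add atoms: tert-butyl(chloro)diphenylsilane, CC(C)(C)[Si](Cl)(c1ccccc1)c1ccccc1
Why: Selective silylation of the primary over the secondary hydroxyl by a bulky silyl chloride (steric differentiation).

Step 21
Reactants: 30 (2S,3S)-1-[(tert-butyldiphenylsilyl)oxy]-2-methyl-5-[(2R)-2-methyloxiran-2-yl]pentan-3-ol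
Product: 31 (2S,3S)-1-[(tert-butyldiphenylsilyl)oxy]-2-methyl-5-[(2R)-2-methyloxiran-2-yl]pentan-3-yl methanesulfonate
Conditions: MsCl, Et3N, CH2Cl2, −20 → 0 °C
Reagents that add atoms: methanesulfonyl chloride, CS(Cl)(=O)=O
Why: Sulfonylation turns C3'–OH into a leaving group with retention and removes the hydroxyl nucleophile that could open the epoxide to a tetrahydrofuran.

Step 22
Reactants: 31 (2S,3S)-1-[(tert-butyldiphenylsilyl)oxy]-2-methyl-5-[(2R)-2-methyloxiran-2-yl]pentan-3-yl methanesulfonate
Product: 32 (2S,3S,6S)-1-[(tert-butyldiphenylsilyl)oxy]-6-hydroperoxy-7-hydroxy-2,6-dimethylheptan-3-yl methanesulfonate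
Conditions: H2O2 (anhydrous, in Et2O, excess), H3PMo12O40 (2 mol %), 0 °C → rt
Reagents that add atoms: hydrogen peroxide, OO
Why: Acid-catalysed perhydrolysis of a 2,2-disubstituted epoxide; under H3PMo12O40 catalysis H2O2 opens the epoxide at the more substituted carbon in a borderline SN2 process with inversion, creating the tertiary C6' hydroperoxide and releasing the CH2OH arm.

Step 23
Reactants: 32 (2S,3S,6S)-1-[(tert-butyldiphenylsilyl)oxy]-6-hydroperoxy-7-hydroxy-2,6-dimethylheptan-3-yl methanesulfonate
Product: 33 [(3R,6S)-3-{(2S)-1-[(tert-butyldiphenylsilyl)oxy]propan-2-yl}-6-methyl-1,2-dioxan-6-yl]methanol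
Conditions: KOt-Bu (1.05 equiv), 18-crown-6, toluene, 0 °C
Reagents that add atoms: none
Why: Intramolecular alkylation of the hydroperoxide anion (6-exo-tet SN2) displaces the C3' mesylate with inversion, closes the 1,2-dioxane and sets C3'–O anti to the Cα methyl; one equivalent of base deprotonates only the far more acidic OOH group.

Step 24
Reactants: 33 [(3R,6S)-3-{(2S)-1-[(tert-butyldiphenylsilyl)oxy]propan-2-yl}-6-methyl-1,2-dioxan-6-yl]methanol
Product: 34 (3R,6S)-3-{(2S)-1-[(tert-butyldiphenylsilyl)oxy]propan-2-yl}-6-methyl-1,2-dioxane-6-carbaldehyde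
Conditions: Dess–Martin periodinane, NaHCO3, CH2Cl2, 0 °C → rt
Reagents that add atoms: none
Why: Dess–Martin oxidation of the neopentyl primary alcohol gives a non-enolisable α-peroxy aldehyde; dialkyl peroxides are inert to the hypervalent iodine reagent.

Step 25
Reactants: 34 (3R,6S)-3-{(2S)-1-[(tert-butyldiphenylsilyl)oxy]propan-2-yl}-6-methyl-1,2-dioxane-6-carbaldehyde
Product: 35 tert-butyl{(2S)-2-[(3R,6S)-6-ethenyl-6-methyl-1,2-dioxan-3-yl]propoxy}diphenylsilane
Conditions: Ph3PCH3Br, KN(SiMe3)2, THF, 0 °C; then 34, −78 → 0 °C
Reagents that add atoms: methyltriphenylphosphonium bromide, C[P+](c1ccccc1)(c1ccccc1)c1ccccc1.[Br-]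
Why: Wittig methylenation with a non-stabilised ylide; the aldehyde has no α-hydrogen, and a phosphorus ylide, unlike a phosphine, does not deoxygenate the peroxide.

Step 26
Reactants: 35 tert-butyl{(2S)-2-[(3R,6S)-6-ethenyl-6-methyl-1,2-dioxan-3-yl]propoxy}diphenylsilane; 18 (4aR,8aS)-1,1,3,6-tetramethyl-1,4,4a,7,8,8a-hexahydronaphthalen-2-yl trifluoromethanesulfonate
Product: 37 tert-butyl{(2S)-2-[(3R,6R)-6-methyl-6-{2-[(4aR,8aS)-1,1,3,6-tetramethyl-1,4,4a,7,8,8a-hexahydronaphthalen-2-yl]ethyl}-1,2-dioxan-3-yl]propoxy}diphenylsilane, via B-alkyl-9-BBN borane 36 (not isolated)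
Conditions: 9-BBN, THF, 0 °C → rt; then 18, PdCl2(dppf) (5 mol %), AsPh3 (10 mol %), Cs2CO3 (aq), DMF, rt
Reagents that add atoms: none
Why: Anti-Markovnikov hydroboration of the vinyl group followed by B-alkyl Suzuki–Miyaura coupling with the enol triflate forms the C2–CH2 bond directly at the final oxidation level, so no alkene has to be reduced beside the ring alkenes; hydroboration and palladium-catalysed coupling both have precedent in the presence of dialkyl peroxides.

Step 27
Reactants: 37 tert-butyl{(2S)-2-[(3R,6R)-6-methyl-6-{2-[(4aR,8aS)-1,1,3,6-tetramethyl-1,4,4a,7,8,8a-hexahydronaphthalen-2-yl]ethyl}-1,2-dioxan-3-yl]propoxy}diphenylsilane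
Product: 38 (2S)-2-[(3R,6R)-6-methyl-6-{2-[(4aR,8aS)-1,1,3,6-tetramethyl-1,4,4a,7,8,8a-hexahydronaphthalen-2-yl]ethyl}-1,2-dioxan-3-yl]propan-1-ol
Conditions: Bu4NF, AcOH (1:1), THF, 0 °C → rt
Reagents that add atoms: none
Why: Fluoride-mediated desilylation, buffered with AcOH so that the medium stays non-basic and a Kornblum–DeLaMare fragmentation at C3'–H is avoided.

Step 28
Reactants: 38 (2S)-2-[(3R,6R)-6-methyl-6-{2-[(4aR,8aS)-1,1,3,6-tetramethyl-1,4,4a,7,8,8a-hexahydronaphthalen-2-yl]ethyl}-1,2-dioxan-3-yl]propan-1-ol
Product: 40 (2R)-2-[(3R,6R)-6-methyl-6-{2-[(4aR,8aS)-1,1,3,6-tetramethyl-1,4,4a,7,8,8a-hexahydronaphthalen-2-yl]ethyl}-1,2-dioxan-3-yl]propanoic acid, via aldehyde 39 (not isolated)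
Conditions: TEMPO (20 mol %), PhI(OAc)2 (2.5 equiv), MeCN/pH 7 buffer, rt
Reagents that add atoms: water, O
Why: Oxoammonium-mediated oxidation takes the primary alcohol through the aldehyde hydrate to the acid under near-neutral conditions that spare the peroxide and both alkenes and leave little time for epimerisation at Cα (whose descriptor changes from S to R only through the CIP ranking).

## Compound list

1 | 2,6-dimethylhept-5-enal (racemic) | CC(C)=CCCC(C)C=O | starting material
2 | prop-1-en-2-ylmagnesium bromide | CC(=C)[Mg]Br | starting material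
3 | 2,4,8-trimethylnona-1,7-dien-3-ol (racemic, both diastereomers) | CC(=C)C(O)C(C)CCC=C(C)C | intermediate
4 | tert-butyldimethyl[(2,4,8-trimethylnona-1,7-dien-3-yl)oxy]silane | CC(=C)C(O[Si](C)(C)C(C)(C)C)C(C)CCC=C(C)C | intermediate
5 | tert-butyl{[6-(5,5-dimethyl-1,2,4-trioxolan-3-yl)-2,4-dimethylhex-1-en-3-yl]oxy}dimethylsilane (ozonide) | CC(=C)C(O[Si](C)(C)C(C)(C)C)C(C)CCC1OOC(C)(C)O1 | intermediate (not isolated)
6 | 5-[(tert-butyldimethylsilyl)oxy]-4,6-dimethylhept-6-enal | CC(=C)C(O[Si](C)(C)C(C)(C)C)C(C)CCC=O | intermediate
7 | but-3-en-2-one | CC(=O)C=C | starting material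
8 | (2S)-5-[(tert-butyldimethylsilyl)oxy]-4,6-dimethyl-2-(3-oxobutyl)hept-6-enal | CC(=C)C(O[Si](C)(C)C(C)(C)C)C(C)C[C@H](CCC(C)=O)C=O | intermediate
9 | (4S)-4-{3-[(tert-butyldimethylsilyl)oxy]-2,4-dimethylpent-4-en-1-yl}cyclohex-2-en-1-one | CC(=C)C(O[Si](C)(C)C(C)(C)C)C(C)C[C@H]1C=CC(=O)CC1 | intermediate
10 | (4R)-4-{3-[(tert-butyldimethylsilyl)oxy]-2,4-dimethylpent-4-en-1-yl}-6-methylcyclohex-2-en-1-one | CC(=C)C(O[Si](C)(C)C(C)(C)C)C(C)C[C@H]1C=CC(=O)C(C)C1 | intermediate (key-step precursor)
11 | (4aR,8aS)-2-[(tert-butyldimethylsilyl)oxy]-1,1,3,6-tetramethyl-cis-decalin-7-one | CC1C[C@H]2CC(C)C(O[Si](C)(C)C(C)(C)C)C(C)(C)[C@H]2CC1=O | intermediate (key-step product)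
12 | (4aR,8aS)-2-[(tert-butyldimethylsilyl)oxy]-1,1,3,6-tetramethyl-7-[(trimethylsilyl)oxy]-1,2,3,4,4a,5,8,8a-octahydronaphthalene | CC=1C[C@H]2CC(C)C(O[Si](C)(C)C(C)(C)C)C(C)(C)[C@H]2CC=1O[Si](C)(C)C | intermediate
13 | (4aR,8aS)-2-[(tert-butyldimethylsilyl)oxy]-1,1,3,6-tetramethyl-1,2,3,4,4a,8a-hexahydronaphthalen-7(8H)-one | CC1=C[C@H]2CC(C)C(O[Si](C)(C)C(C)(C)C)C(C)(C)[C@H]2CC1=O | intermediate
14 | 7,7-ethylenedithio ketal (1,3-dithiolane) of 13 | CC1=C[C@H]2CC(C)C(O[Si](C)(C)C(C)(C)C)C(C)(C)[C@H]2CC13SCCS3 | intermediate
15 | tert-butyldimethyl{[(4aR,8aS)-1,1,3,6-tetramethyl-1,2,3,4,4a,7,8,8a-octahydronaphthalen-2-yl]oxy}silane | CC1=C[C@H]2CC(C)C(O[Si](C)(C)C(C)(C)C)C(C)(C)[C@H]2CC1 | intermediate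
16 | (4aR,8aS)-1,1,3,6-tetramethyl-1,2,3,4,4a,7,8,8a-octahydronaphthalen-2-ol | CC1=C[C@H]2CC(C)C(O)C(C)(C)[C@H]2CC1 | intermediate
17 | (4aR,8aS)-1,1,3,6-tetramethyl-3,4,4a,7,8,8a-hexahydronaphthalen-2(1H)-one | CC1=C[C@H]2CC(C)C(=O)C(C)(C)[C@H]2CC1 | intermediate
18 | (4aR,8aS)-1,1,3,6-tetramethyl-1,4,4a,7,8,8a-hexahydronaphthalen-2-yl trifluoromethanesulfonate | CC1=C[C@H]2CC(C)=C(OS(=O)(=O)C(F)(F)F)C(C)(C)[C@H]2CC1 | intermediate
19 | 2-methylprop-2-en-1-ol | CC(=C)CO | starting material
20 | [(2S)-2-methyloxiran-2-yl]methanol | C[C@@]1(CO1)CO | intermediate (not isolated)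
21 | [(2R)-2-methyloxiran-2-yl]methyl 4-methylbenzenesulfonate | C[C@@]1(CO1)COS(=O)(=O)c1ccc(C)cc1 | intermediate
22 | prop-2-en-1-ylmagnesium bromide | C=CC[Mg]Br | starting material
23 | (2R)-2-hydroxy-2-methylhex-5-en-1-yl 4-methylbenzenesulfonate | C=CCC[C@@](C)(O)COS(=O)(=O)c1ccc(C)cc1 | intermediate (not isolated)
24 | (2R)-2-(but-3-en-1-yl)-2-methyloxirane | C[C@]1(CO1)CCC=C | intermediate
25 | (2R)-2-methyl-2-[2-(1,2,4-trioxolan-3-yl)ethyl]oxirane (ozonide) | C[C@]1(CO1)CCC2OOCO2 | intermediate (not isolated)
26 | 3-[(2R)-2-methyloxiran-2-yl]propanal | C[C@]1(CO1)CCC=O | intermediate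
27 | (4R)-4-benzyl-3-propanoyl-1,3-oxazolidin-2-one | CCC(=O)N1C(=O)OC[C@H]1Cc1ccccc1 | starting material
28 | (4R)-4-benzyl-3-{(2R,3S)-3-hydroxy-2-methyl-5-[(2R)-2-methyloxiran-2-yl]pentanoyl}-1,3-oxazolidin-2-one | C[C@]1(CO1)CC[C@@H]([C@@H](C)C(=O)N2C(=O)OC[C@H]2Cc2ccccc2)O | intermediate
29 | (2S,3S)-2-methyl-5-[(2R)-2-methyloxiran-2-yl]pentane-1,3-diol | C[C@]1(CO1)CC[C@@H]([C@@H](C)CO)O | intermediate
30 | (2S,3S)-1-[(tert-butyldiphenylsilyl)oxy]-2-methyl-5-[(2R)-2-methyloxiran-2-yl]pentan-3-ol | C[C@]1(CO1)CC[C@@H]([C@@H](C)CO[Si](c2ccccc2)(c2ccccc2)C(C)(C)C)O | intermediate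
31 | (2S,3S)-1-[(tert-butyldiphenylsilyl)oxy]-2-methyl-5-[(2R)-2-methyloxiran-2-yl]pentan-3-yl methanesulfonate | C[C@]1(CO1)CC[C@@H]([C@@H](C)CO[Si](c2ccccc2)(c2ccccc2)C(C)(C)C)OS(C)(=O)=O | intermediate
32 | (2S,3S,6S)-1-[(tert-butyldiphenylsilyl)oxy]-6-hydroperoxy-7-hydroxy-2,6-dimethylheptan-3-yl methanesulfonate | OC[C@@](C)(OO)CC[C@@H]([C@@H](C)CO[Si](c1ccccc1)(c1ccccc1)C(C)(C)C)OS(C)(=O)=O | intermediate
33 | [(3R,6S)-3-{(2S)-1-[(tert-butyldiphenylsilyl)oxy]propan-2-yl}-6-methyl-1,2-dioxan-6-yl]methanol | OC[C@]1(C)CC[C@H]([C@@H](C)CO[Si](c2ccccc2)(c2ccccc2)C(C)(C)C)OO1 | intermediate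
34 | (3R,6S)-3-{(2S)-1-[(tert-butyldiphenylsilyl)oxy]propan-2-yl}-6-methyl-1,2-dioxane-6-carbaldehyde | O=C[C@]1(C)CC[C@H]([C@@H](C)CO[Si](c2ccccc2)(c2ccccc2)C(C)(C)C)OO1 | intermediate
35 | tert-butyl{(2S)-2-[(3R,6S)-6-ethenyl-6-methyl-1,2-dioxan-3-yl]propoxy}diphenylsilane | C=C[C@]1(C)CC[C@H]([C@@H](C)CO[Si](c2ccccc2)(c2ccccc2)C(C)(C)C)OO1 | intermediate
36 | 9-{2-[(3R,6R)-3-{(2S)-1-[(tert-butyldiphenylsilyl)oxy]propan-2-yl}-6-methyl-1,2-dioxan-6-yl]ethyl}-9-borabicyclo[3.3.1]nonane | B1(CC[C@]2(C)CC[C@H]([C@@H](C)CO[Si](c3ccccc3)(c3ccccc3)C(C)(C)C)OO2)C2CCCC1CCC2 | intermediate (not isolated)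
37 | tert-butyl{(2S)-2-[(3R,6R)-6-methyl-6-{2-[(4aR,8aS)-1,1,3,6-tetramethyl-1,4,4a,7,8,8a-hexahydronaphthalen-2-yl]ethyl}-1,2-dioxan-3-yl]propoxy}diphenylsilane | CC1=C[C@H]2CC(C)=C(CC[C@]3(C)CC[C@H]([C@@H](C)CO[Si](c4ccccc4)(c4ccccc4)C(C)(C)C)OO3)C(C)(C)[C@H]2CC1 | intermediate
38 | (2S)-2-[(3R,6R)-6-methyl-6-{2-[(4aR,8aS)-1,1,3,6-tetramethyl-1,4,4a,7,8,8a-hexahydronaphthalen-2-yl]ethyl}-1,2-dioxan-3-yl]propan-1-ol | CC1=C[C@H]2CC(C)=C(CC[C@]3(C)CC[C@H]([C@@H](C)CO)OO3)C(C)(C)[C@H]2CC1 | intermediate
39 | (2R)-2-[(3R,6R)-6-methyl-6-{2-[(4aR,8aS)-1,1,3,6-tetramethyl-1,4,4a,7,8,8a-hexahydronaphthalen-2-yl]ethyl}-1,2-dioxan-3-yl]propanal | CC1=C[C@H]2CC(C)=C(CC[C@]3(C)CC[C@H]([C@@H](C)C=O)OO3)C(C)(C)[C@H]2CC1 | intermediate (not isolated)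
40 | (2R)-2-[(3R,6R)-6-methyl-6-{2-[(4aR,8aS)-1,1,3,6-tetramethyl-1,4,4a,7,8,8a-hexahydronaphthalen-2-yl]ethyl}-1,2-dioxan-3-yl]propanoic acid (CNP0122760.1) | CC1=C[C@H]2CC(C)=C(CC[C@]3(C)CC[C@H]([C@@H](C)C(=O)O)OO3)C(C)(C)[C@H]2CC1 | target

## Step count and least certain steps

Total step count: 28. Longest linear sequence: 17 steps (steps 1–14, then 26–28); the dioxane branch (steps 15–25) joins at step 26.

**Step 7 (key step).**
- What may go wrong: premature reduction of the tertiary radical (net hydrogenation of the isopropenyl group) before it reaches C8a, or a 1,5-hydrogen shift from the allylic C4a–H that would erode the controlling stereocentre. Some tether diastereomers may also close with lower cis selectivity, because the C2 and C3 substituents must fit the chair-like transition state.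
- Fallback (from 10, back at 11): generate the same radical without a metal hydride present. Mukaiyama hydration of 10 (Co(acac)2, PhSiH3, O2-saturated i-PrOH, 0 °C, where oxygen trapping should outrun cyclisation) gives the tertiary alcohol F1. Acylation with methyl chlorooxoacetate (Et3N, DMAP) gives the methyl oxalate F2, and saponification with one equivalent of CsOH gives the caesium oxalate F3. Visible-light photoredox decarboxylation of F3 (Ir[dF(CF3)ppy]2(dtbbpy)PF6, blue light, DME/DMF, H2O) releases the tertiary radical, which cyclises onto the enone in the same 6-exo mode to give 11.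

**Step 22.**
- What may go wrong: partial loss of configuration at C6' if the opening drifts towards a carbocation, or rearrangement of the epoxide to a carbonyl compound. In the following step 23, base-induced fragmentation of the β-hydroxy hydroperoxide can compete with ring closure.
- Fallback (from 31, back at 33, bypassing step 23): reverse the order of the two C–O bond formations. Displacement of the mesylate of 31 with 2-methoxypropan-2-yl hydroperoxide and KOt-Bu in DMF (inversion at C3') gives the peroxyketal F6. Mild acid removes the ketal to the hydroperoxide F7. Camphorsulfonic acid in CH2Cl2 then closes F7 onto the tertiary epoxide carbon (6-exo, inversion at C6') to give 33.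

**Step 11.**
- What may go wrong: migration of the C5=C6 double bond towards C6=C7, or its saturation, on the nickel surface during C–S hydrogenolysis. The acidic step 10 may also epimerise C4a through a dienol.
- Fallback (from 13, back at 15): a double 1,3-transposition that fixes the alkene position by mechanism. Nucleophilic epoxidation of 13 (t-BuOOH, DBU, CH2Cl2) gives the epoxy ketone F4. Wharton transposition (N2H4·H2O, AcOH, MeOH) gives the allylic alcohol F5 with the hydroxyl at C5 and the alkene at C6=C7. Mitsunobu displacement of F5 with 2-nitrobenzenesulfonylhydrazide (PPh3, diethyl azodicarboxylate, −30 °C → rt), then loss of sulfinic acid and dinitrogen with transposition of the double bond, delivers hydrogen to C7 and gives 15.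

**Step 26.**
- What may go wrong: cleavage of the O–O bond by the borane or by zerovalent palladium and its ligands, or slow transmetallation and reductive elimination at the hindered tetrasubstituted triflate, so that protodeboronation or β-hydride elimination takes over.
- Fallback (from 18 and 34, back at 37): olefination and diimide reduction, both long used beside peroxides. Methoxycarbonylation of 18 (Pd(OAc)2, PPh3, CO, MeOH, Et3N, DMF, 60 °C) gives the ester F8. Reduction with i-Bu2AlH (CH2Cl2, −78 °C) gives the allylic alcohol F9, and PPh3·HBr in MeOH gives the phosphonium bromide F10. Deprotonation of F10 with n-BuLi (THF, −78 °C) and Wittig reaction with 34 give the diene F11 as an E/Z mixture. Diimide (KO2CN=NCO2K, AcOH, MeOH, 0 °C → rt) reduces only the disubstituted double bond of F11 and gives 37.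

## Further compounds

F1 | step 7 | (4R)-4-{3-[(tert-butyldimethylsilyl)oxy]-4-hydroxy-2,4-dimethylpentyl}-6-methylcyclohex-2-en-1-one | CC(C)(O)C(O[Si](C)(C)C(C)(C)C)C(C)C[C@H]1C=CC(=O)C(C)C1
F2 | step 7 | 3-[(tert-butyldimethylsilyl)oxy]-2,4-dimethyl-5-[(1R)-5-methyl-4-oxocyclohex-2-en-1-yl]pentan-2-yl methyl oxalate | COC(=O)C(=O)OC(C)(C)C(O[Si](C)(C)C(C)(C)C)C(C)C[C@H]1C=CC(=O)C(C)C1
F3 | step 7 | caesium 2-({3-[(tert-butyldimethylsilyl)oxy]-2,4-dimethyl-5-[(1R)-5-methyl-4-oxocyclohex-2-en-1-yl]pentan-2-yl}oxy)-2-oxoacetate | [Cs+].[O-]C(=O)C(=O)OC(C)(C)C(O[Si](C)(C)C(C)(C)C)C(C)C[C@H]1C=CC(=O)C(C)C1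
F4 | step 11 | 5,6-epoxide of 13 (5,6-epoxy-2-[(tert-butyldimethylsilyl)oxy]-1,1,3,6-tetramethyl-cis-decalin-7-one) | CC13OC3[C@H]2CC(C)C(O[Si](C)(C)C(C)(C)C)C(C)(C)[C@H]2CC1=O
F5 | step 11 | (4aS,8aS)-2-[(tert-butyldimethylsilyl)oxy]-1,1,3,6-tetramethyl-1,2,3,4,4a,5,8,8a-octahydronaphthalen-5-ol | CC=1C(O)[C@H]2CC(C)C(O[Si](C)(C)C(C)(C)C)C(C)(C)[C@H]2CC=1
F6 | step 22 | tert-butyl{[(2S,3R)-3-[(2-methoxypropan-2-yl)peroxy]-2-methyl-5-[(2R)-2-methyloxiran-2-yl]pentyl]oxy}diphenylsilane | C[C@]1(CO1)CC[C@H]([C@@H](C)CO[Si](c2ccccc2)(c2ccccc2)C(C)(C)C)OOC(C)(C)OC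
F7 | step 22 | tert-butyl{[(2S,3R)-3-hydroperoxy-2-methyl-5-[(2R)-2-methyloxiran-2-yl]pentyl]oxy}diphenylsilane | C[C@]1(CO1)CC[C@H]([C@@H](C)CO[Si](c2ccccc2)(c2ccccc2)C(C)(C)C)OO
F8 | step 26 | methyl (4aR,8aS)-1,1,3,6-tetramethyl-1,4,4a,7,8,8a-hexahydronaphthalene-2-carboxylate | CC1=C[C@H]2CC(C)=C(C(=O)OC)C(C)(C)[C@H]2CC1
F9 | step 26 | [(4aR,8aS)-1,1,3,6-tetramethyl-1,4,4a,7,8,8a-hexahydronaphthalen-2-yl]methanol | CC1=C[C@H]2CC(C)=C(CO)C(C)(C)[C@H]2CC1
F10 | step 26 | triphenyl{[(4aR,8aS)-1,1,3,6-tetramethyl-1,4,4a,7,8,8a-hexahydronaphthalen-2-yl]methyl}phosphonium bromide | CC1=C[C@H]2CC(C)=C(C[P+](c3ccccc3)(c3ccccc3)c3ccccc3)C(C)(C)[C@H]2CC1.[Br-]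
F11 | step 26 | tert-butyl{(2S)-2-[(3R,6S)-6-methyl-6-{2-[(4aR,8aS)-1,1,3,6-tetramethyl-1,4,4a,7,8,8a-hexahydronaphthalen-2-yl]ethenyl}-1,2-dioxan-3-yl]propoxy}diphenylsilane (E/Z mixture) | CC1=C[C@H]2CC(C)=C(C=C[C@]3(C)CC[C@H]([C@@H](C)CO[Si](c4ccccc4)(c4ccccc4)C(C)(C)C)OO3)C(C)(C)[C@H]2CC1
A1 | alternative 1 | 5-hydroxy-3,7,11-trimethyldodeca-2,6,10-trien-1-yl acetate (5-hydroxyfarnesyl acetate) | CC(C)=CCCC(C)=CC(O)CC(C)=CCOC(C)=O
A2 | alternative 1 | [(4aR,8aS)-1,1,3,6-tetramethyl-1,4,4a,7,8,8a-hexahydronaphthalen-2-yl]methyl acetate | CC1=C[C@H]2CC(C)=C(COC(C)=O)C(C)(C)[C@H]2CC1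
A3 | alternative 2 | tert-butyl{[(2S,3R)-3-hydroperoxy-2-methyl-5-[(2R)-2-methyloxiran-2-yl]pentyl]oxy}diphenylsilane | C[C@]1(CO1)CC[C@H]([C@@H](C)CO[Si](c2ccccc2)(c2ccccc2)C(C)(C)C)OO
A4 | alternative 2 | [(3R,6S)-3-{(2S)-1-[(tert-butyldiphenylsilyl)oxy]propan-2-yl}-6-methyl-1,2-dioxan-6-yl]methanol | OC[C@]1(C)CC[C@H]([C@@H](C)CO[Si](c2ccccc2)(c2ccccc2)C(C)(C)C)OO1
A5 | alternative 3 | tert-butyldimethyl{[(2E)-4-methylpenta-2,4-dien-1-yl]oxy}silane | C=C(C)/C=C/CO[Si](C)(C)C(C)(C)C
A6 | alternative 3 | prop-2-enal | C=CC=O
A7 | alternative 3 | (1S,2R)-2-{[(tert-butyldimethylsilyl)oxy]methyl}-4-methylcyclohex-3-ene-1-carbaldehyde | CC1=C[C@@H](CO[Si](C)(C)C(C)(C)C)[C@@H](C=O)CC1
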